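**Plan**

The target is read as a trans-(2S,3S)-2-aryl-3-aroyl-2,3-dihydrobenzofuran that carries an (E)-2'-hydroxychalcone arm at C5.
Cuts: (a) four MOM ethers; (b) the C(=O)–CH= bond of the enone, giving a 5-ethynyldihydrobenzofuran and a salicylaldehyde; (c) the aryl–C(=O) bond of the C3 ketone, giving a Weinreb amide and an aryllithium; (d) C5–C(sp); (e) ring bond C2–C3, giving an aryldiazoacetate; (f) the benzyl–O bond.
Forward: ether formation, diazo transfer, closure of the five-membered O-ring by carbene C–H insertion, alkyne at C5, aroyl group at C3, one atom-economical union of the alkyne with the second resorcinol carbonyl unit, then MOM removal.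
Enabling feature: the free OH on C2' of the chalcone resorcinol ring lies ortho to the enone carbonyl carbon. The corresponding aldehyde therefore forms a five-membered O,C-chelated acyl rhodium hydride (Rh–O–C2'–C1'–C(=O)), which adds across a terminal C≡C without decarbonylation, so no olefination, oxidation or foreign directing group is needed.
Stereochemistry: C2 comes from the chiral dirhodium catalyst, which chooses between the enantiotopic benzylic hydrogens. C3 is set by equilibration to trans under control of C2. The E alkene comes from syn hydrorhodation.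

Key step: step 11

Assumption: by analogy with related aryldiazoacetate insertions, the (R)-configured phthaloyl-tert-leucinate catalyst is expected to select the hydrogen whose replacement gives 2S; if the sense were opposite, the mirror-image catalyst would be used and nothing else would change.

**Route**

Step 1
Reactants: 1 4-(methoxymethoxy)benzaldehyde
Product: 2 [4-(methoxymethoxy)phenyl]methanol
Conditions: NaBH4, MeOH, 0 °C
Reagents that add atoms: none
Why: Borohydride reduction of an aromatic aldehyde is routine and leaves the MOM acetal untouched.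

Step 2
Reactants: 2 [4-(methoxymethoxy)phenyl]methanol; 3 methyl 2-(5-bromo-2-hydroxyphenyl)acetate
Product: 4 methyl 2-(5-bromo-2-{[4-(methoxymethoxy)benzyl]oxy}phenyl)acetate
Conditions: PPh3, DIAD, THF, 0 °C → rt
Reagents that add atoms: none
Why: Mitsunobu etherification joins the phenol to the activated primary benzylic alcohol under near-neutral conditions, which avoids base-induced lactonisation of 3 to the benzofuranone.

Step 3
Reactants: 4 methyl 2-(5-bromo-2-{[4-(methoxymethoxy)benzyl]oxy}phenyl)acetate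
Product: 5 methyl 2-(5-bromo-2-{[4-(methoxymethoxy)benzyl]oxy}phenyl)-2-diazoacetate
Conditions: p-ABSA, DBU, MeCN, 0 °C → rt
Reagents that add atoms: 4-acetamidobenzenesulfonyl azide (p-ABSA), CC(=O)Nc1ccc(cc1)S(=O)(=O)N=[N+]=[N-]
Why: Regitz diazo transfer to the DBU enolate of an arylacetate is the standard entry to donor/acceptor aryldiazoacetates, and the ether, bromide and acetal are inert to it.

Step 4
Reactants: 5 methyl 2-(5-bromo-2-{[4-(methoxymethoxy)benzyl]oxy}phenyl)-2-diazoacetate
Product: 7 methyl (2S,3S)-5-bromo-2-[4-(methoxymethoxy)phenyl]-2,3-dihydro-1-benzofuran-3-carboxylate (trans), via cis ester 6 (not isolated)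
Conditions: Rh2(R-PTTL)4 (1 mol %), toluene, −60 °C; then NaOMe (0.3 equiv), MeOH, 0 °C → rt
Reagents that add atoms: none
Why: Enantioselective intramolecular 1,5 C–H insertion of the donor/acceptor rhodium carbene into the p-alkoxy-activated benzylic C–H bond closes the ring through C2–C3, the chiral carboxylate pocket choosing one enantiotopic hydrogen and so fixing C2 as S with kinetic cis geometry, after which methoxide equilibrates the acidic C3–H to the less crowded trans ester without touching C2.

Step 5
Reactants: 7 methyl (2S,3S)-5-bromo-2-[4-(methoxymethoxy)phenyl]-2,3-dihydro-1-benzofuran-3-carboxylate; 8 ethynyl(trimethyl)silane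
Product: 9 methyl (2S,3S)-2-[4-(methoxymethoxy)phenyl]-5-[(trimethylsilyl)ethynyl]-2,3-dihydro-1-benzofuran-3-carboxylate
Conditions: PdCl2(PhCN)2 (3 mol %), P(t-Bu)3 (6 mol %), CuI (2 mol %), i-Pr2NH, dioxane, rt
Reagents that add atoms: none
Why: Sonogashira coupling with a bulky electron-rich phosphine lets the electron-rich aryl bromide react at room temperature, so the C3 centre meets only a mild amine base and already holds its thermodynamic configuration.

Step 6
Reactants: 9 methyl (2S,3S)-2-[4-(methoxymethoxy)phenyl]-5-[(trimethylsilyl)ethynyl]-2,3-dihydro-1-benzofuran-3-carboxylate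
Product: 10 (2S,3S)-N-methoxy-N-methyl-2-[4-(methoxymethoxy)phenyl]-5-[(trimethylsilyl)ethynyl]-2,3-dihydro-1-benzofuran-3-carboxamide
Conditions: MeNHOMe·HCl, i-PrMgCl, THF, −20 → 0 °C
Reagents that add atoms: N,O-dimethylhydroxylamine hydrochloride, CNOC.Cl
Why: Aminolysis of the methyl ester by the magnesium amide is the usual direct route to a Weinreb amide, and any transient enolisation at C3 returns to the favoured trans isomer.

Step 7
Reactants: 11 4-bromobenzene-1,3-diol
Product: 12 1-bromo-2,4-bis(methoxymethoxy)benzene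
Conditions: MOMCl, i-Pr2NEt, CH2Cl2, 0 °C → rt
Reagents that add atoms: chloromethyl methyl ether (MOMCl), COCCl
Why: Double O-alkylation of the phenols with MOMCl is routine and gives a group that withstands, and by chelation stabilises, the ortho-lithio species needed next.

Step 8
Reactants: 10 (2S,3S)-N-methoxy-N-methyl-2-[4-(methoxymethoxy)phenyl]-5-[(trimethylsilyl)ethynyl]-2,3-dihydro-1-benzofuran-3-carboxamide; 12 1-bromo-2,4-bis(methoxymethoxy)benzene
Product: 14 [2,4-bis(methoxymethoxy)phenyl]{(2S,3S)-2-[4-(methoxymethoxy)phenyl]-5-[(trimethylsilyl)ethynyl]-2,3-dihydro-1-benzofuran-3-yl}methanone, via aryllithium 13 (not isolated)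
Conditions: 12, n-BuLi, THF, −78 °C; then 10, −78 → −40 °C; aq NH4Cl
Reagents that add atoms: none
Why: Bromine–lithium exchange followed by Weinreb ketone synthesis stops at the chelated tetrahedral adduct, so no over-addition occurs, the silyl cap removes the acidic alkyne hydrogen, and the trans relationship at C2/C3 is the stable one.

Step 9
Reactants: 14 [2,4-bis(methoxymethoxy)phenyl]{(2S,3S)-2-[4-(methoxymethoxy)phenyl]-5-[(trimethylsilyl)ethynyl]-2,3-dihydro-1-benzofuran-3-yl}methanone
Product: 15 [2,4-bis(methoxymethoxy)phenyl]{(2S,3S)-5-ethynyl-2-[4-(methoxymethoxy)phenyl]-2,3-dihydro-1-benzofuran-3-yl}methanone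
Conditions: TBAF (1.2 equiv), AcOH (1.2 equiv), THF, 0 °C
Reagents that add atoms: none
Why: Fluoride-induced protodesilylation of an alkynylsilane is fast even when buffered, and the buffer keeps the medium non-basic so that the C3–H ketone is not enolised and the ring oxygen is not lost by β-elimination.

Step 10
Reactants: 16 2,4-dihydroxybenzaldehyde
Product: 17 2-hydroxy-4-(methoxymethoxy)benzaldehyde
Conditions: MOMCl (1.05 equiv), K2CO3, acetone, 0 °C → rt
Reagents that add atoms: chloromethyl methyl ether (MOMCl), COCCl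
Why: Regioselective O-alkylation takes place at the more acidic 4-OH because the 2-OH is held in a hydrogen bond to the formyl oxygen, which leaves free exactly the hydroxyl group that the key step needs.

Step 11
Reactants: 15 [2,4-bis(methoxymethoxy)phenyl]{(2S,3S)-5-ethynyl-2-[4-(methoxymethoxy)phenyl]-2,3-dihydro-1-benzofuran-3-yl}methanone; 17 2-hydroxy-4-(methoxymethoxy)benzaldehyde
Product: 18 (E)-3-{(2S,3S)-3-[2,4-bis(methoxymethoxy)benzoyl]-2-[4-(methoxymethoxy)phenyl]-2,3-dihydro-1-benzofuran-5-yl}-1-[2-hydroxy-4-(methoxymethoxy)phenyl]prop-2-en-1-one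
Conditions: [RhCl(cod)]2 (2.5 mol %), dppf (5 mol %), Na2CO3 (10 mol %), toluene, 90 °C, slow addition of 15 to 17 (1.3 equiv)
Reagents that add atoms: none
Why: Carbonate turns the C2–OH of 17 into a rhodium(I) phenoxide, the neighbouring aldehyde C–H adds oxidatively to give a five-membered acyl(hydrido)rhodium(III) chelate (Rh, O, C2, C1, acyl C), the terminal alkyne of 15 inserts syn into Rh–H, and C(acyl)–C(vinyl) reductive elimination releases the enone and rhodium(I). The closest known reaction type is the chelation-assisted rhodium-catalysed intermolecular hydroacylation of alkynes with salicylaldehydes, which gives 2-alkenoylphenols. No ring of the product is closed and no stereocentre is made; the only ring is the transient rhodacycle, whose filled coordination site blocks CO de-insertion and hence decarbonylation. The E geometry follows from syn hydrorhodation and stereoretentive reductive elimination, and it is also the thermodynamic geometry of a chalcone. The step needs linear regioselectivity (Rh on the terminal carbon, H on the aryl-bearing carbon), which the bulky dihydrobenzofuranyl substituent and the wide-bite-angle dppf ligand should favour, and it needs a single reactive aldehyde–phenol pair, which is secured because every other phenol is a MOM ether and 15 has no formyl group. C2 and C3 are not touched, since only catalytic insoluble carbonate is present and C3 already holds its thermodynamic trans configuration.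

Step 12
Reactants: 18 (E)-3-{(2S,3S)-3-[2,4-bis(methoxymethoxy)benzoyl]-2-[4-(methoxymethoxy)phenyl]-2,3-dihydro-1-benzofuran-5-yl}-1-[2-hydroxy-4-(methoxymethoxy)phenyl]prop-2-en-1-one
Product: 19 (E)-3-[(2S,3S)-3-(2,4-dihydroxybenzoyl)-2-(4-hydroxyphenyl)-2,3-dihydro-1-benzofuran-5-yl]-1-(2,4-dihydroxyphenyl)prop-2-en-1-one (target)
Conditions: HCl (1.25 M in MeOH), THF, 40 °C
Reagents that add atoms: none
Why: Acid-catalysed acetal exchange with methanol is the usual way to unmask MOM-protected hydroxychalcones, and the stereocentres are self-correcting because enolisation at C3 or reversible ionisation at C2 alone would each return to the trans isomer dictated by the other centre.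

**Compound list**

1 | 4-(methoxymethoxy)benzaldehyde | COCOc1ccc(C=O)cc1 | starting material
2 | [4-(methoxymethoxy)phenyl]methanol | COCOc1ccc(CO)cc1 | intermediate
3 | methyl 2-(5-bromo-2-hydroxyphenyl)acetate | COC(=O)Cc1cc(Br)ccc1O | starting material
4 | methyl 2-(5-bromo-2-{[4-(methoxymethoxy)benzyl]oxy}phenyl)acetate | COC(=O)Cc1cc(Br)ccc1OCc1ccc(OCOC)cc1 | intermediate
5 | methyl 2-(5-bromo-2-{[4-(methoxymethoxy)benzyl]oxy}phenyl)-2-diazoacetate | COC(=O)C(=[N+]=[N-])c1cc(Br)ccc1OCc1ccc(OCOC)cc1 | intermediate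
6 | methyl (2S,3R)-5-bromo-2-[4-(methoxymethoxy)phenyl]-2,3-dihydro-1-benzofuran-3-carboxylate (cis, not isolated) | Brc1ccc2c(c1)[C@@H](C(=O)OC)[C@@H](c1ccc(OCOC)cc1)O2 | intermediate
7 | methyl (2S,3S)-5-bromo-2-[4-(methoxymethoxy)phenyl]-2,3-dihydro-1-benzofuran-3-carboxylate (trans) | Brc1ccc2c(c1)[C@H](C(=O)OC)[C@@H](c1ccc(OCOC)cc1)O2 | intermediate
8 | ethynyl(trimethyl)silane | C#C[Si](C)(C)C | starting material
9 | methyl (2S,3S)-2-[4-(methoxymethoxy)phenyl]-5-[(trimethylsilyl)ethynyl]-2,3-dihydro-1-benzofuran-3-carboxylate | C[Si](C)(C)C#Cc1ccc2c(c1)[C@H](C(=O)OC)[C@@H](c1ccc(OCOC)cc1)O2 | intermediate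
10 | (2S,3S)-N-methoxy-N-methyl-2-[4-(methoxymethoxy)phenyl]-5-[(trimethylsilyl)ethynyl]-2,3-dihydro-1-benzofuran-3-carboxamide | C[Si](C)(C)C#Cc1ccc2c(c1)[C@H](C(=O)N(C)OC)[C@@H](c1ccc(OCOC)cc1)O2 | intermediate
11 | 4-bromobenzene-1,3-diol | Oc1ccc(Br)c(O)c1 | starting material
12 | 1-bromo-2,4-bis(methoxymethoxy)benzene | COCOc1ccc(Br)c(OCOC)c1 | intermediate
13 | [2,4-bis(methoxymethoxy)phenyl]lithium (not isolated) | [Li]c1ccc(OCOC)cc1OCOC | intermediate
14 | [2,4-bis(methoxymethoxy)phenyl]{(2S,3S)-2-[4-(methoxymethoxy)phenyl]-5-[(trimethylsilyl)ethynyl]-2,3-dihydro-1-benzofuran-3-yl}methanone | C[Si](C)(C)C#Cc1ccc2c(c1)[C@H](C(=O)c1ccc(OCOC)cc1OCOC)[C@@H](c1ccc(OCOC)cc1)O2 | intermediate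
15 | [2,4-bis(methoxymethoxy)phenyl]{(2S,3S)-5-ethynyl-2-[4-(methoxymethoxy)phenyl]-2,3-dihydro-1-benzofuran-3-yl}methanone | C#Cc1ccc2c(c1)[C@H](C(=O)c1ccc(OCOC)cc1OCOC)[C@@H](c1ccc(OCOC)cc1)O2 | intermediate
16 | 2,4-dihydroxybenzaldehyde | O=Cc1ccc(O)cc1O | starting material
17 | 2-hydroxy-4-(methoxymethoxy)benzaldehyde | O=Cc1ccc(OCOC)cc1O | intermediate
18 | (E)-3-{(2S,3S)-3-[2,4-bis(methoxymethoxy)benzoyl]-2-[4-(methoxymethoxy)phenyl]-2,3-dihydro-1-benzofuran-5-yl}-1-[2-hydroxy-4-(methoxymethoxy)phenyl]prop-2-en-1-one | O=C(/C=C/c1ccc2c(c1)[C@H](C(=O)c1ccc(OCOC)cc1OCOC)[C@@H](c1ccc(OCOC)cc1)O2)c1ccc(OCOC)cc1O | intermediate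
19 | (E)-3-[(2S,3S)-3-(2,4-dihydroxybenzoyl)-2-(4-hydroxyphenyl)-2,3-dihydro-1-benzofuran-5-yl]-1-(2,4-dihydroxyphenyl)prop-2-en-1-one | O=C(/C=C/c1ccc2c(c1)[C@H](C(=O)c1ccc(O)cc1O)[C@@H](c1ccc(O)cc1)O2)c1ccc(O)cc1O | target

**Step count**

Total step count: 12.
Longest linear sequence: 10 (steps 1, 2, 3, 4, 5, 6, 8, 9, 11, 12).

**Steps most likely to fail**

1. Step 11.
Risk: hydrorhodation in the opposite sense, oligomerisation of the terminal alkyne on rhodium, or oxa-Michael closure of the product phenoxide onto the new enone.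
Fallback, from 15 back to 19: the same C(acyl)–C(vinyl) bond is made by cross-coupling in place of C–H activation.
- Pd2(dba)3/PCy3-catalysed hydrostannation of 15 with Bu3SnH should give the (E)-vinylstannane F1.
- Separately, aryllithium 13 (made as in step 8) is carboxylated with CO2 to 2,4-bis(methoxymethoxy)benzoic acid F2. This acid is condensed with 4-methylbenzenethiol (EDC, DMAP, CH2Cl2) to the S-aryl thioester F3.
- A Liebeskind–Srogl-type coupling of F1 and F3 (Pd catalyst, copper(I) diphenylphosphinate, neutral, THF) should give the penta-MOM chalcone F4.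
- The conditions of step 12 then remove all five MOM groups to reach 19.

2. Step 8.
Risk: deprotonation of the doubly activated C3–H of 10 by the aryllithium in place of carbonyl addition, possibly followed by β-elimination of the ring oxygen.
Fallback, from 10 back to 14: the electrophile is changed to an aldehyde, which takes up aryllithiums much faster than it is enolised.
- DIBAL-H (THF, −78 °C) should reduce 10 to the 3-carbaldehyde F5.
- Addition of 13 at −78 °C should give the secondary carbinol F6 as a mixture of epimers at the carbinol carbon, which is of no consequence.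
- Dess–Martin periodinane (NaHCO3, CH2Cl2) then returns ketone 14.

3. Step 4.
Risk: poor discrimination between the two enantiotopic benzylic hydrogens, or carbene dimerisation.
Fallback, from 5 back to 7: catalyst control is replaced by a covalent resolution.
- Rh2(OAc)4 in CH2Cl2 followed by NaOMe/MeOH should give the racemic trans ester F7.
- LiOH (THF/H2O, 0 °C) should give the racemic trans acid F8.
- Activation with pivaloyl chloride/Et3N and acylation of lithiated (S)-4-benzyloxazolidin-2-one should give two diastereomers, the (2S,3S) imide F9 and the (2R,3R) imide F10.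
- These would be separated by chromatography or crystallisation and assigned by X-ray analysis with bromine as the heavy atom.
- NaOMe in MeOH at 0 °C then converts F9 into 7.

**Further compounds**

F1 | step 11 | [2,4-bis(methoxymethoxy)phenyl]{(2S,3S)-2-[4-(methoxymethoxy)phenyl]-5-[(E)-2-(tributylstannyl)ethenyl]-2,3-dihydro-1-benzofuran-3-yl}methanone | CCCC[Sn](CCCC)(CCCC)/C=C/c1ccc2c(c1)[C@H](C(=O)c1ccc(OCOC)cc1OCOC)[C@@H](c1ccc(OCOC)cc1)O2
F2 | step 11 | 2,4-bis(methoxymethoxy)benzoic acid | COCOc1ccc(C(=O)O)c(OCOC)c1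
F3 | step 11 | S-(4-methylphenyl) 2,4-bis(methoxymethoxy)benzenecarbothioate | COCOc1ccc(C(=O)Sc2ccc(C)cc2)c(OCOC)c1
F4 | step 11 | (E)-3-{(2S,3S)-3-[2,4-bis(methoxymethoxy)benzoyl]-2-[4-(methoxymethoxy)phenyl]-2,3-dihydro-1-benzofuran-5-yl}-1-[2,4-bis(methoxymethoxy)phenyl]prop-2-en-1-one | O=C(/C=C/c1ccc2c(c1)[C@H](C(=O)c1ccc(OCOC)cc1OCOC)[C@@H](c1ccc(OCOC)cc1)O2)c1ccc(OCOC)cc1OCOC
F5 | step 8 | (2S,3S)-2-[4-(methoxymethoxy)phenyl]-5-[(trimethylsilyl)ethynyl]-2,3-dihydro-1-benzofuran-3-carbaldehyde | C[Si](C)(C)C#Cc1ccc2c(c1)[C@H](C=O)[C@@H](c1ccc(OCOC)cc1)O2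
F6 | step 8 | [2,4-bis(methoxymethoxy)phenyl]{trans-2-[4-(methoxymethoxy)phenyl]-5-[(trimethylsilyl)ethynyl]-2,3-dihydro-1-benzofuran-3-yl}methanol, ring centres as in 14, both carbinol epimers | C[Si](C)(C)C#Cc1ccc2c(c1)[C@H](C(O)c1ccc(OCOC)cc1OCOC)[C@@H](c1ccc(OCOC)cc1)O2
F7 | step 4 | racemic trans methyl 5-bromo-2-[4-(methoxymethoxy)phenyl]-2,3-dihydro-1-benzofuran-3-carboxylate (both enantiomers) | Brc1ccc2c(c1)[C@H](C(=O)OC)[C@@H](c1ccc(OCOC)cc1)O2.Brc1ccc2c(c1)[C@@H](C(=O)OC)[C@H](c1ccc(OCOC)cc1)O2
F8 | step 4 | racemic trans 5-bromo-2-[4-(methoxymethoxy)phenyl]-2,3-dihydro-1-benzofuran-3-carboxylic acid (both enantiomers) | Brc1ccc2c(c1)[C@H](C(=O)O)[C@@H](c1ccc(OCOC)cc1)O2.Brc1ccc2c(c1)[C@@H](C(=O)O)[C@H](c1ccc(OCOC)cc1)O2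
F9 | step 4 | (4S)-4-benzyl-3-{(2S,3S)-5-bromo-2-[4-(methoxymethoxy)phenyl]-2,3-dihydro-1-benzofuran-3-carbonyl}-1,3-oxazolidin-2-one | Brc1ccc2c(c1)[C@H](C(=O)N1[C@@H](Cc3ccccc3)COC1=O)[C@@H](c1ccc(OCOC)cc1)O2
F10 | step 4 | (4S)-4-benzyl-3-{(2R,3R)-5-bromo-2-[4-(methoxymethoxy)phenyl]-2,3-dihydro-1-benzofuran-3-carbonyl}-1,3-oxazolidin-2-one | Brc1ccc2c(c1)[C@@H](C(=O)N1[C@@H](Cc3ccccc3)COC1=O)[C@H](c1ccc(OCOC)cc1)O2
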